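You asked for a quick number, and a target curve that goes flat invites the reading in your forecast: “The enzyme is dead by 6 d.” I read birch, the flask in question, differently.

| setting | birch | maple | flask |
|---|---|---|---|
| starting material | 0.20 M | 0.20 M | 0.20 M |
| free enzyme | 1.3 µM | 2.6 µM | 1.3 µM |
| temperature | 30 °C | 36 °C | 30 °C |
| remark | the very flask that is asked about, followed so far | run made earlier |  |
| time |  |  | 6.0 d |

| run | time / h | target / % | starting material / % |
|---|---|---|---|
| birch | 10.0 | 17.8 | 81.3 |
| birch | 15.0 | 23.1 | 76.2 |
| birch | 20.0 | 26.1 | 72.1 |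
| birch | 30.0 | 28.9 | 66.8 |
| birch | 50.0 | 30.4 | 62.0 |
| birch | 72.0 | 29.8 | 57.9 |
| birch | 120 | 27.4 | 53.7 |
| maple | 3.00 | 15.4 | 85.0 |
| maple | 6.00 | 18.6 | 79.9 |
| maple | 10.0 | 20.4 | 77.4 |
| maple | 12.0 | 19.9 | 76.6 |
| maple | 15.0 | 19.5 | 76.6 |
| maple | 20.0 | 19.7 | 74.8 |

(readings scatter by 0.3 percentage points)
- ochre: at 6.0 d take out 90 % of the target then present, then wait 3.0 d
- green: change nothing and wait 3.0 d more
- teal: at 6.0 d add free enzyme, 50.0 % of the amount charged, then wait 3.0 d
- violet: at 6.0 d raise the temperature by 20 K, then wait 3.0 d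
- what is taken out of target is counted as made
- additions bring no volume worth counting
* target, in percent of the starting material first charged, at 6.0 d
* what to do for the largest gain in target; "none" if nothing gains more than 2 percentage points (ochre / green / teal / violet / none)
* target present, with what was taken out counted in, in percent of the starting material first charged, after ochre
* target present, with what was taken out counted in, in percent of the starting material first charged, after teal

From 72.0 h to 120 h birch's starting material still falls, from 57.9 % to 53.7 %, while c(target)/c(starting material) reads 0.515 and then 0.510. Maple, with more enzyme at 36 °C, levels at a lower ratio, 0.263. So I take the level for a balance kept by working enzyme (a pre-equilibrium), with target leaking slowly out of it. Then target is a fixed share f of the pool S, and the leak acts on that share: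

S = c(starting material) + c(target)
f = c(target)/S = 33.8 %
dS/dt = −λS, so S(t) = S(a) exp(−λ(t − a))
λ = ln[S(50.0 h)/S(120 h)]/(120 h − 50.0 h) = 0.00186 h⁻¹

I call λ, the fraction of the pool lost per hour, the leak constant. Over 3.0 d it keeps a factor 0.874.

My reckoning:

S at 6.0 d = 77.6 %, target = 26.2 %
green and teal: 22.9 %
ochre: 23.6 % taken out, then 39.5 % in total

Ochre assumes the balance refills, and birch climbed to 28.9 % within 30.0 h, shorter than 3.0 d. Violet I expect to lose, as a guess: maple, which differs from birch in enzyme as well as in temperature, levels at the lower ratio.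

Your forecast says 25.8 %, ochre, 29.2 % after ochre and 27.7 % after teal. We agree on the choice and nearly on the present target, but I put ochre higher and teal lower.

The flask gives 25.6 %; ochre wins, with 38.8 %, and teal gives 22.4 %. In the flask at 144 h, free enzyme stands at 59.1 % of the catalyst charged, complex at 34.8 %, unfolded enzyme at 6.13 %.

    free enzyme → unfolded enzyme (k = 7.50 × 10⁻⁴ h⁻¹, Ea = 268 kJ mol⁻¹)
    starting material + free enzyme ⇌ complex (K = 5.80 L mol⁻¹, k = 1.40 × 10⁶ L mol⁻¹ h⁻¹, Ea = 36.0 kJ mol⁻¹, ΔH = −1.00 kJ mol⁻¹)
    complex ⇌ free enzyme + target (K = 0.0930 M, k = 7200 h⁻¹, Ea = 69.0 kJ mol⁻¹, ΔH = −86.0 kJ mol⁻¹)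
    target → over-reaction product (k = 0.00610 h⁻¹, Ea = 108 kJ mol⁻¹)
    (constants at 30 °C)

On this flask the factor 0.874 takes 3.2 percentage points off target over the green wait, and green loses 3.5 points. Left ten times as long, λ reckons 25.6 % down to 2.30 %, and the flask then holds 1.80 % at 1440 h.

The readings are simulated with made-up constants.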